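Assumption: the target is delivered as the free base, and compounds 1, 2, 6, 8, 9 and 14 are taken as commercial.

## Retrosynthetic overview
1. The target comes from (−)-spectaline by O-acetylation with the nitrogen protonated.
2. The piperidine is the only permanent ring and is formed last. The δ-amino ketone condenses to a cyclic ketimine, and face-selective hydrogenation then sets C6.
3. The C3–C4 bond is the new step. A D-alaninol-derived Boc-oxazolidine (temporary ring, formed first, supplies C2) undergoes photocatalytic C–H Giese alkylation with a C17 vinyl ketone, trans-selectively, which sets C3.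
4. The vinyl ketone comes from 12-bromododecanoic acid, ethyl acetoacetate (methyl ketone end) and a vinylstannane (enone end).

## Route

**Step 1**
Reactants: 1, 12-bromododecanoic acid; 2, ethyl acetoacetate
Product: 3, 13-(ethoxycarbonyl)-14-oxopentadecanoic acid (racemic at C13)
Conditions: NaOEt (2.2 equiv), NaI (cat.), EtOH, reflux, 16 h; aq HCl work-up
Reagents that add atoms: ethyl acetoacetate, CCOC(=O)CC(C)=O
Why: Acetoacetic ester synthesis; the soft enolate displaces the primary bromide (SN2) faster than the carboxylate does, and the racemic α-centre is erased in step 2.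

**Step 2**
Reactants: 3
Product: 4, 14-oxopentadecanoic acid
Conditions: 2 M aq NaOH, rt, 6 h; then H2SO4 to pH 1, reflux, 2 h
Reagents that add atoms: none
Why: Ketonic hydrolysis and decarboxylation of the β-keto ester; the remote carboxylic acid is untouched.

**Step 3**
Reactants: 4
Product: 5, 14-oxopentadecanoyl chloride
Conditions: (COCl)2 (1.3 equiv), DMF (cat.), CH2Cl2, 0 °C to rt; evaporate
Reagents that add atoms: oxalyl chloride, O=C(Cl)C(=O)Cl
Why: Vilsmeier-type acid chloride formation; the isolated methyl ketone is inert under these brief, mild conditions.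

**Step 4**
Reactants: 5; 6, tributyl(vinyl)stannane
Product: 7, heptadec-1-ene-3,16-dione
Conditions: Pd(PPh3)4 (2 mol %), THF, 50 °C, 3 h; aq KF work-up; use at once
Reagents that add atoms: tributyl(vinyl)stannane, C=C[Sn](CCCC)(CCCC)CCCC
Why: Acylative Stille coupling (acid chloride plus vinylstannane); it is neutral and chemoselective, so the methyl ketone needs no protection.

**Step 5**
Reactants: 8, N-Boc-D-alaninol [tert-butyl (R)-(1-hydroxypropan-2-yl)carbamate]; 9, 2,2-dimethoxypropane
Product: 10, tert-butyl (4R)-2,2,4-trimethyl-1,3-oxazolidine-3-carboxylate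
Conditions: 9 (5 equiv), p-TsOH·H2O (5 mol %), CH2Cl2, rt to reflux
Reagents that add atoms: 2,2-dimethoxypropane, COC(C)(C)OC
Why: N,O-acetonide formation by transacetalisation; the chiral-pool centre (future C2, R) is not touched.

**Step 6 (new transformation)**
Reactants: 10 (3 equiv, excess recovered); 7 (1 equiv, added over 6 h)
Product: 11, tert-butyl (4R,5R)-2,2,4-trimethyl-5-(3,16-dioxoheptadecyl)-1,3-oxazolidine-3-carboxylate (4,5-trans)
Conditions: (nBu4N)4[W10O32] (2 mol %), 390 nm LEDs, MeCN/CH2Cl2 4:1, N2, 20 °C; minor 4,5-cis isomer removed by chromatography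
Reagents that add atoms: none (7 and 10 are the only atom sources)
Why: Proposed new method: photoexcited decatungstate should abstract a hydridic O–CH2 hydrogen (C5–H) of 10, because the only other activated C–H (C4–H) is tertiary, wedged between Boc and CMe2, and lies near the nodal plane of the carbamate nitrogen (A(1,3) strain makes the 4-methyl pseudo-axial) so it gains little α-amino stabilisation; the nucleophilic α-oxy radical then adds to the CH2 terminus of enone 7 anti to the pseudo-axial 4-methyl, giving the 4,5-trans (5R) product that contains the target's C3–C4 bond and C3 stereocentre, and back hydrogen transfer from reduced tungstate to the α-keto radical closes the cycle; the closest known reaction type is the decatungstate-photocatalysed Giese C–H alkylation of ethers and diol acetonides, which has not been shown at the O–CH2 of 4-substituted N-Boc-oxazolidines.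

**Step 7**
Reactants: 11
Product: 12, 14-[(5R,6R)-5-hydroxy-6-methyl-3,4,5,6-tetrahydropyridin-2-yl]tetradecan-2-one (cyclic ketimine, used crude)
Conditions: TFA/CH2Cl2/H2O 10:10:1, 0 °C to rt, 2 h; evaporate; sat. aq NaHCO3/CH2Cl2
Reagents that add atoms: none
Why: Acidolysis removes Boc and the acetonide, and on neutralisation the primary amine condenses with the δ-ketone (six-membered imine) in preference to the remote ketone; C2 and C3 are unaffected.

**Step 8**
Reactants: 12
Product: 13, (−)-spectaline, 14-[(2S,5R,6R)-5-hydroxy-6-methylpiperidin-2-yl]tetradecan-2-one (all-cis)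
Conditions: H2 (1 atm), 10% Pd/C, MeOH, rt
Reagents that add atoms: none
Why: Heterogeneous hydrogenation of a Δ1-piperideine; the imine binds through the face opposite the C2-methyl and axial C3-OH, so H reaches C6 cis to H-2 and gives the 2,6-cis, all-cis (6S) piperidine, while the dialkyl ketone is inert at 1 atm.

**Step 9**
Reactants: 13; 14, acetyl chloride
Product: 15, (−)-3-O-acetylspectaline, (2R,3R,6S)-2-methyl-6-(13-oxotetradecyl)piperidin-3-yl acetate
Conditions: AcCl (3 equiv), TFA, 0 °C to rt, 4 h; evaporate; cold aq NaHCO3/CH2Cl2
Reagents that add atoms: acetyl chloride, CC(=O)Cl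
Why: Chemoselective O-acylation of an amino alcohol in strong acid; the hindered 2,6-disubstituted nitrogen is fully protonated, so only the C3-OH is acetylated, with retention because no C–O bond is broken.

## Compound list
| No. | Name | SMILES | Role |
|---|---|---|---|
| 1 | 12-bromododecanoic acid | OC(=O)CCCCCCCCCCCBr | starting material |
| 2 | ethyl acetoacetate | CCOC(=O)CC(C)=O | starting material |
| 3 | 13-(ethoxycarbonyl)-14-oxopentadecanoic acid | CCOC(=O)C(CCCCCCCCCCCC(=O)O)C(C)=O | intermediate |
| 4 | 14-oxopentadecanoic acid | CC(=O)CCCCCCCCCCCCC(=O)O | intermediate |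
| 5 | 14-oxopentadecanoyl chloride | CC(=O)CCCCCCCCCCCCC(=O)Cl | intermediate |
| 6 | tributyl(vinyl)stannane | C=C[Sn](CCCC)(CCCC)CCCC | starting material |
| 7 | heptadec-1-ene-3,16-dione | C=CC(=O)CCCCCCCCCCCCC(C)=O | intermediate |
| 8 | N-Boc-D-alaninol | C[C@H](CO)NC(=O)OC(C)(C)C | starting material |
| 9 | 2,2-dimethoxypropane | COC(C)(C)OC | starting material |
| 10 | tert-butyl (4R)-2,2,4-trimethyloxazolidine-3-carboxylate | C[C@@H]1COC(C)(C)N1C(=O)OC(C)(C)C | intermediate |
| 11 | tert-butyl (4R,5R)-2,2,4-trimethyl-5-(3,16-dioxoheptadecyl)oxazolidine-3-carboxylate | C[C@@H]1[C@@H](CCC(=O)CCCCCCCCCCCCC(C)=O)OC(C)(C)N1C(=O)OC(C)(C)C | intermediate |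
| 12 | 14-[(5R,6R)-5-hydroxy-6-methyl-3,4,5,6-tetrahydropyridin-2-yl]tetradecan-2-one | CC(=O)CCCCCCCCCCCCC1=N[C@H](C)[C@H](O)CC1 | intermediate |
| 13 | (−)-spectaline | CC(=O)CCCCCCCCCCCC[C@H]1CC[C@@H](O)[C@@H](C)N1 | intermediate |
| 14 | acetyl chloride | CC(=O)Cl | starting material |
| 15 | (−)-3-O-acetylspectaline | CC(=O)CCCCCCCCCCCC[C@H]1CC[C@@H](OC(C)=O)[C@@H](C)N1 | target |

## Summary
Total steps: 9. Longest linear sequence: 8 (steps 1–4, then 6–9).

Steps most likely to fail:

1. **Step 6 (new C–H Giese alkylation).**
   - Risks: hydrogen abstraction at C4–H or at the chain methylenes of 7, modest trans:cis ratio, and enone oligomerisation.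
   - Fallback (known chemistry): generate the same C5 radical regiospecifically by photoredox decarboxylative Giese addition.
   - Radical precursor: (4R)-3-Boc-2,2,4-trimethyloxazolidine-5-carboxylic acid, made from methyl (R)-3-(Boc-amino)butanoate by enolate hydroxylation with a Davis oxaziridine, acetonide formation and LiOH hydrolysis. Its C5 configuration does not matter.
   - Coupling: the acid is joined to 7 with Ir[dF(CF3)ppy]2(dtbbpy)PF6, K2HPO4 and blue LEDs to give 11.
2. **Step 9 (O-selective acetylation).**
   - Risks: N-acetylation, O-to-N acyl migration on work-up, and enol acetate formation at the ketone.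
   - Fallback: use a protecting-group sequence of N-Cbz formation (CbzCl, K2CO3), then Ac2O/DMAP, then neutral hydrogenolysis (H2, Pd/C, EtOAc).
3. **Step 4 (making and handling vinyl ketone 7).**
   - Risks: polymerisation and decarbonylation.
   - Fallback: change the order of bond formation. Use commercial N-methoxy-N-methylacrylamide as the radical acceptor in step 6.
   - The side chain is then installed by Weinreb ketone synthesis with the Grignard reagent of 14-bromotetradecan-2-one ethylene ketal. The ketal is cleaved in step 7 together with Boc and the acetonide.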